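**Plan**

- Retrosynthesis: the C1 carbinol goes back to the aryl ketone and the ortho methoxy group of ring A to a phenol. The ring A–C1 bond and the neighbouring ring A–O bond are then cut together, and last the C3–ring B bond.
- Enabling feature: ring A carries C1 and an oxygen on adjacent ring carbons, with two more methoxy groups on the two carbons across the ring. This is symmetrical 4,5-dimethoxybenzyne plus the carbon and one oxygen of a carboxyl group.
- Forward: ring B is joined to C3 by opening (R)-β-butyrolactone with an aryl copper reagent. The resulting acid is inserted into the aryne (made from 3,4-dimethoxyphenol), which attaches ring A as a hydroxyaryl ketone. O-methylation and ketone reduction finish; both benzene rings are bought and no ring is built.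
- Stereochemistry: C3 (S) comes from the lactone by SN2 inversion and stays β to the carbonyl. C1 (R) is set last by catalyst-controlled Corey–Bakshi–Shibata reduction.

Key step: step 4

Remark: the chain is numbered C1 (carbinol), C2 (CH2), C3 (CH–CH3), C4 (CH3); ring A is the aryl group on C1, ring B the one on C3; the target is read as (1R,3S)-1,3-bis(2,4,5-trimethoxyphenyl)butan-1-ol.

**Route**

Step 1
Reactants: 1 3,4-dimethoxyphenol
Product: 2 2-bromo-4,5-dimethoxyphenol
Conditions: NBS (1.0 equiv), CH2Cl2, −20 → 0 °C
Reagents that add atoms: N-bromosuccinimide, BrN1C(=O)CCC1=O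
Why: Electrophilic aromatic bromination of a phenol: C6, ortho to the hydroxyl and para to the 3-methoxy group, is the most activated open position, whereas C2 is flanked by two substituents, so one equivalent of NBS at low temperature should brominate there alone.

Step 2
Reactants: 2 2-bromo-4,5-dimethoxyphenol
Product: 5 4,5-dimethoxy-2-(trimethylsilyl)phenyl trifluoromethanesulfonate, via trimethylsilyl ether 3 (not isolated), via lithium silylphenoxide 4 (not isolated)
Conditions: HMDS, THF, reflux, then evaporation; n-BuLi, THF, −100 → −80 °C; Tf2O, −100 °C → rt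
Reagents that add atoms: hexamethyldisilazane, C[Si](C)(C)N[Si](C)(C)C; trifluoromethanesulfonic anhydride, O=S(=O)(OS(=O)(=O)C(F)(F)F)C(F)(F)F
Why: O-Silylation, bromine–lithium exchange and retro-Brook rearrangement (1,3 shift of silicon from oxygen to the aryl carbanion, driven by formation of lithium phenoxide 4) followed by O-triflation of that phenoxide is the standard one-flask route from ortho-bromophenols to ortho-silylaryl triflates, and the methoxy groups are inert to n-BuLi at −100 °C.

Step 3
Reactants: 6 1-bromo-2,4,5-trimethoxybenzene; 7 (R)-β-butyrolactone [(R)-4-methyloxetan-2-one]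
Product: 9 (S)-3-(2,4,5-trimethoxyphenyl)butanoic acid, via aryl Grignard reagent 8 (not isolated)
Conditions: 6, Mg, THF, reflux; then 8 (1.3 equiv) added slowly to 7, CuBr·SMe2 (10 mol%), THF/Me2S, −30 → 0 °C; 1 M HCl
Reagents that add atoms: none
Why: Copper-catalysed SN2 ring opening of a β-lactone by a Grignard reagent: the soft aryl copper species attacks the β-carbon with alkyl–oxygen cleavage and inversion, so the R lactone should deliver the 3S acid in one operation, with C3 ending up β to the carboxyl group and therefore configurationally safe.

Step 4
Reactants: 9 (S)-3-(2,4,5-trimethoxyphenyl)butanoic acid; 5 4,5-dimethoxy-2-(trimethylsilyl)phenyl trifluoromethanesulfonate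
Product: 12 (S)-1-(2-hydroxy-4,5-dimethoxyphenyl)-3-(2,4,5-trimethoxyphenyl)butan-1-one, via 4,5-dimethoxybenzyne 10 (not isolated), via cesium benzoxetenolate 11 (not isolated)
Conditions: 5 (1.5 equiv), CsF (4 equiv), THF (dilute), 125 °C, sealed tube; aqueous NH4Cl
Reagents that add atoms: none
Why: Fluoride removes the silyl group of 5 and triflate departs to give aryne 10; the cesium carboxylate of 9 adds through oxygen to one carbon of the strained triple bond, and the aryl anion generated on the adjacent carbon attacks the ester carbonyl, closing the four-membered benzoxetene alkoxide 11 (4-exo-trig, not retained), which opens by C–O cleavage to the phenoxide of the ortho-hydroxyaryl ketone, so that the ring A–C1 and ring A–O bonds form in one flask. This is the known fluoride-induced insertion of arynes into the C–O bond of carboxylic acids, in effect an aryne-triggered anionic ortho-Fries-type acyl shift. No ring is kept and no stereocentre is created; C3 lies β to the reacting carbonyl, carries no acidic hydrogen and should pass through unchanged. Regiochemistry does not arise because 10 is symmetrical, with hydrogen on both carbons beside the triple bond and the two methoxy groups across the ring, so either sense of addition gives the 2-hydroxy-4,5-dimethoxyphenyl ketone. The selectivity needed is acyl transfer to the aryl anion ahead of its protonation to the simple aryl ester, which hot aprotic THF with excess CsF favours, and single arylation, which the low nucleophilicity of the hydrogen-bonded ortho-acyl phenoxide should secure.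

Step 5
Reactants: 12 (S)-1-(2-hydroxy-4,5-dimethoxyphenyl)-3-(2,4,5-trimethoxyphenyl)butan-1-one
Product: 13 (S)-1,3-bis(2,4,5-trimethoxyphenyl)butan-1-one
Conditions: MeI, K2CO3, DMF, 40 °C
Reagents that add atoms: iodomethane, CI
Why: Williamson O-methylation of the hydrogen-bonded phenol; carbonate in DMF is basic enough for the phenol but does not alkylate the ketone α-carbon, and C3 has no acidic hydrogen.

Step 6
Reactants: 13 (S)-1,3-bis(2,4,5-trimethoxyphenyl)butan-1-one
Product: 14 (1R,3S)-1,3-bis(2,4,5-trimethoxyphenyl)butan-1-ol (CNP0503344.1)
Conditions: (S)-Me-CBS (20 mol%), BH3·SMe2, THF, −20 °C; MeOH, then aqueous NaHCO3; chromatography on Et3N-deactivated silica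
Reagents that add atoms: none
Why: Corey–Bakshi–Shibata reduction: the (S)-oxazaborolidine ((S)-1-methyl-3,3-diphenyltetrahydro-1H,3H-pyrrolo[1,2-c][1,3,2]oxazaborole) binds the ketone anti to the aryl group, which acts as the large substituent, and directs borane hydride to the Si face, setting C1 as R under catalyst control independently of the remote C3 centre; the quench is kept non-acidic because the product is a readily ionised electron-rich benzylic alcohol.

**Compound list**

1 | 3,4-dimethoxyphenol | COc1ccc(O)cc1OC | starting material
2 | 2-bromo-4,5-dimethoxyphenol | COc1cc(O)c(Br)cc1OC | intermediate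
3 | (2-bromo-4,5-dimethoxyphenoxy)trimethylsilane | COc1cc(O[Si](C)(C)C)c(Br)cc1OC | intermediate
4 | lithium 4,5-dimethoxy-2-(trimethylsilyl)phenoxide | [Li+].[O-]c1cc(OC)c(OC)cc1[Si](C)(C)C | intermediate
5 | 4,5-dimethoxy-2-(trimethylsilyl)phenyl trifluoromethanesulfonate | COc1cc(OS(=O)(=O)C(F)(F)F)c([Si](C)(C)C)cc1OC | intermediate
6 | 1-bromo-2,4,5-trimethoxybenzene | COc1cc(OC)c(Br)cc1OC | starting material
7 | (R)-β-butyrolactone [(R)-4-methyloxetan-2-one] | C[C@@H]1CC(=O)O1 | starting material
8 | (2,4,5-trimethoxyphenyl)magnesium bromide | COc1cc(OC)c([Mg]Br)cc1OC | intermediate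
9 | (S)-3-(2,4,5-trimethoxyphenyl)butanoic acid | OC(=O)C[C@H](C)c1cc(OC)c(OC)cc1OC | intermediate
10 | 4,5-dimethoxybenzyne (1,2-didehydro-4,5-dimethoxybenzene) | COC1=CC#CC=C1OC | intermediate
11 | cesium 4,5-dimethoxy-2-[(2S)-2-(2,4,5-trimethoxyphenyl)propyl]-2H-1-benzoxet-2-olate | [Cs+].[O-]C1(C[C@H](C)c2cc(OC)c(OC)cc2OC)Oc2cc(OC)c(OC)cc21 | intermediate
12 | (S)-1-(2-hydroxy-4,5-dimethoxyphenyl)-3-(2,4,5-trimethoxyphenyl)butan-1-one | COc1cc(O)c(C(=O)C[C@H](C)c2cc(OC)c(OC)cc2OC)cc1OC | intermediate
13 | (S)-1,3-bis(2,4,5-trimethoxyphenyl)butan-1-one | COc1cc(OC)c(C(=O)C[C@H](C)c2cc(OC)c(OC)cc2OC)cc1OC | intermediate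
14 | (1R,3S)-1,3-bis(2,4,5-trimethoxyphenyl)butan-1-ol | COc1cc(OC)c([C@H](O)C[C@H](C)c2cc(OC)c(OC)cc2OC)cc1OC | target

**Count**

Total steps: 6. Longest linear sequence: 5 steps (steps 1, 2, 4, 5, 6, from 3,4-dimethoxyphenol); the acid branch is 4 steps (3, 4, 5, 6).

**Steps most likely to fail**

Step 4 (key step). What may go wrong: the aryl anion formed after carboxylate addition is protonated (by the acid, by bifluoride or by the α-CH2 of the ester) faster than it attacks the carbonyl, so that material drains into the simple aryl ester. The product phenoxide may also be arylated by surplus aryne. Fallback: the ring A–C1 bond is made by aryl-metal addition to an activated amide, ring A arriving with all three methoxy groups in place. Setting out from acid 9, coupling with N,O-dimethylhydroxylamine hydrochloride (EDC·HCl, N-methylmorpholine, CH2Cl2, rt) should give (S)-N-methoxy-N-methyl-3-(2,4,5-trimethoxyphenyl)butanamide F1. Bromide 6 is converted with n-BuLi (THF, −78 °C) into (2,4,5-trimethoxyphenyl)lithium F2. F2 should add once to F1 through the chelated tetrahedral adduct and release ketone 13 on aqueous NH4Cl work-up. The route is rejoined at 13, and step 5 is then not needed.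

Step 3. What may go wrong: the hindered ortho-methoxyaryl copper species attacks the acyl carbon of the lactone (acyl–oxygen cleavage) or acts as a base (β-elimination to crotonate) instead of displacing at the secondary β-carbon. The displacement may also not be cleanly invertive. Fallback: C3 is set by auxiliary-controlled conjugate addition. (R)-4-Phenyloxazolidin-2-one is N-acylated (n-BuLi, THF, −78 °C; (E)-but-2-enoyl chloride) to (R)-3-[(E)-but-2-enoyl]-4-phenyloxazolidin-2-one F3. Setting out from bromide 6 through Grignard reagent 8, addition to F3 with CuBr·SMe2 (THF/Me2S, −20 °C) should give (R)-4-phenyl-3-[(S)-3-(2,4,5-trimethoxyphenyl)butanoyl]oxazolidin-2-one F4. The aryl group should add to the magnesium-chelated s-cis enoyl imide on the face away from the 4-phenyl group, and F4 is recrystallised to a single diastereomer. LiOH/H2O2 (THF/H2O, 0 °C) cleaves the exocyclic acyl group as (S)-3-(2,4,5-trimethoxyphenyl)butaneperoxoic acid F5, which Na2SO3 reduces to acid 9, where the route is rejoined; the auxiliary is recovered.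

Step 6. What may go wrong: poor facial selectivity, because the ortho-methoxy group twists ring A out of conjugation and can bind borane, so that uncatalysed or mis-oriented hydride delivery competes and both C1 epimers form. Partial ionisation of the benzylic C–O bond during work-up would have the same effect. Fallback: selectivity is replaced by separation and recycling. Setting out from ketone 13, NaBH4 (MeOH/THF, 0 °C) should give both C1 epimers. These are diastereomers and are separated by chromatography on Et3N-deactivated silica into 14 and (1S,3S)-1,3-bis(2,4,5-trimethoxyphenyl)butan-1-ol F6. F6 is oxidised back to 13 with MnO2 (CH2Cl2, rt), a reagent selective for benzylic alcohols, and reduced again; the route is rejoined at 14.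

**Further compounds**

F1 | step 4 | (S)-N-methoxy-N-methyl-3-(2,4,5-trimethoxyphenyl)butanamide | CON(C)C(=O)C[C@H](C)c1cc(OC)c(OC)cc1OC
F2 | step 4 | (2,4,5-trimethoxyphenyl)lithium | [Li]c1cc(OC)c(OC)cc1OC
F3 | step 3 | (R)-3-[(E)-but-2-enoyl]-4-phenyloxazolidin-2-one | C/C=C/C(=O)N1[C@H](c2ccccc2)COC1=O
F4 | step 3 | (R)-4-phenyl-3-[(S)-3-(2,4,5-trimethoxyphenyl)butanoyl]oxazolidin-2-one | O=C(C[C@H](C)c1cc(OC)c(OC)cc1OC)N1[C@H](c2ccccc2)COC1=O
F5 | step 3 | (S)-3-(2,4,5-trimethoxyphenyl)butaneperoxoic acid | OOC(=O)C[C@H](C)c1cc(OC)c(OC)cc1OC
F6 | step 6 | (1S,3S)-1,3-bis(2,4,5-trimethoxyphenyl)butan-1-ol | COc1cc(OC)c([C@@H](O)C[C@H](C)c2cc(OC)c(OC)cc2OC)cc1OC
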